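**Retrosynthetic overview**

1. The target is reached by five-fold desilylation of its penta-TBS ether 11, which comes from a Heck coupling (C5–vinyl bond) of the 5-bromo-2,3-diaryl-2,3-dihydrobenzofuran 7 with styrene 10.
2. The dihydrofuran ring of 7 (O1, C2, C3, C3a, C7a) is made by a two-atom ring expansion of the cyclopropane (C3a, C3, C2) in spirodienone 6, formed in the same flask by asymmetric carbene transfer from o-quinone diazide 5 to tris-silylated resveratrol 2. This one operation makes C3a–C3 and C2–O1, sets both stereocentres and restores the benzo ring.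
3. Enabling feature: O1 sits on C7a ortho to C3a, so C3a/C7a–O1 is a masked 2-oxocyclohexadienylidene. C2 carries a para-oxygenated aryl ring, so the cyclopropane bond C3a–C2 is a donor–acceptor bond that heterolyses. C2–C3 with its two aryl groups is resveratrol itself.
4. Ring order: only the dihydrofuran ring is built. The benzo ring is carried as a cyclohexadienone through 5 and 6 and re-aromatised in the key step. The three outer arenes are bought.

Key step: step 3

Assumption: the sense of induction of the Rh(II) catalyst in step 3 cannot be predicted with certainty; the route is written for the catalyst antipode that delivers (3S). TBS = tert-butyldimethylsilyl.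

**Step 1**
Reactants: 1 resveratrol
Product: 2 (E)-3,5,4'-tris(tert-butyldimethylsilyloxy)stilbene
Conditions: TBSCl, imidazole, DMF, rt
Reagents that add atoms: tert-butyldimethylsilyl chloride, CC(C)(C)[Si](C)(C)Cl
Why: Imidazole-promoted silylation of all three phenols is routine for resveratrol and leaves the E-alkene untouched; no stereocentre is formed.

**Step 2**
Reactants: 3 2-amino-4-bromophenol
Product: 5 quinone diazide 4-bromo-6-diazocyclohexa-2,4-dien-1-one, via 5-bromo-2-hydroxybenzenediazonium chloride 4 (not isolated)
Conditions: NaNO2, aq HCl, 0 °C; then NaHCO3 (pH 7), extraction into CH2Cl2, 0 °C, dark; used at once as a dried solution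
Reagents that add atoms: sodium nitrite, [Na+].[O-]N=O
Why: Diazotisation of an o-aminophenol followed by deprotonation of the o-hydroxybenzenediazonium salt is the classical entry to o-quinone diazides (diazo oxides), the bromine staying inert, and the energetic product is kept cold, dark and in solution.

**Step 3**
Reactants: 2 (E)-3,5,4'-tris(tert-butyldimethylsilyloxy)stilbene; 5 4-bromo-6-diazocyclohexa-2,4-dien-1-one
Product: 7 (2S,3S)-5-bromo-3-[3,5-bis(tert-butyldimethylsilyloxy)phenyl]-2-[4-(tert-butyldimethylsilyloxy)phenyl]-2,3-dihydrobenzofuran, via spirodienone cyclopropane 6 (not isolated)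
Conditions: Rh2(TCPTTL)4 (1 mol %, antipode chosen to deliver the 3S configuration of 7), PhCF3/CH2Cl2, 4 Å MS, 0 °C → rt, slow addition of 5 (1.5 equiv), dark; then 40 °C
Reagents that add atoms: none
Why: Proposed new method: Rh(II)-mediated loss of N2 from 5 should give an electrophilic o-quinoid (2-oxocyclohexadienylidene) carbene that adds to the stilbene C=C of 2 in an asynchronous [2+1] cycloaddition (cyclopropane closure by carbene addition), the carbene carbon bonding first to the alkene carbon that carries the 3,5-bis(silyloxy)phenyl ring, to give the spiro[2.5]octa-5,7-dien-4-one 6. In 6 the bond from the spiro carbon to the carbon bearing the 4-silyloxyphenyl ring is a donor–acceptor cyclopropane bond that heterolyses to a phenoxide/p-oxybenzyl cation pair, and the phenoxide oxygen closes on the cation (5-exo-trig), which is a Cloke–Wilson-type cyclopropyl ketone to dihydrofuran ring expansion (three to five ring atoms) driven by strain release and by rearomatisation of the benzo ring. The closest known reactions are Rh(II)-catalysed cyclopropanations of alkenes with p-quinone diazides to spiro[2.5]octadienones, formal [3+2] cycloadditions of diazonaphthoquinones and cyclic 2-diazo-1,3-diones with styrenes and enol ethers, Cloke–Wilson rearrangements of spiro[2.5]octane-4,8-diones and enantioselective cyclopropanations with cyclic acceptor carbenes under Rh(II) phthalimido-tert-leucinate catalysis; the combination on a monocyclic o-quinone diazide and a 1,2-diarylethene with asymmetric induction is not established. C3 is set in the carbene transfer by the chiral catalyst (choice of alkene enantioface) and is untouched by the ring expansion, while C2 is set under control of C3: the E-alkene geometry is carried into the trans-cyclopropane and, by least-motion collapse of the ion pair and the reversibility of C2–O ionisation, into the more stable 2,3-trans ring. The step needs regioselectivity (oxygen to the 4-oxyphenyl carbon), secured because only the para-oxygenated ring stabilises a benzylic cation whereas the meta-silyloxy groups do not, and chemoselectivity for the alkene over the electron-rich arenes and over carbene dimerisation, secured by the bulky silyl ethers that flank the nucleophilic ring positions and by slow addition of 5.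

**Step 4**
Reactants: 8 3,5-dihydroxybenzaldehyde
Product: 9 3,5-bis(tert-butyldimethylsilyloxy)benzaldehyde
Conditions: TBSCl, imidazole, DMF, rt
Reagents that add atoms: tert-butyldimethylsilyl chloride, CC(C)(C)[Si](C)(C)Cl
Why: Standard imidazole-promoted silylation of both phenols, with the aldehyde unaffected and no stereocentre involved.

**Step 5**
Reactants: 9 3,5-bis(tert-butyldimethylsilyloxy)benzaldehyde
Product: 10 3,5-bis(tert-butyldimethylsilyloxy)styrene
Conditions: Ph3PCH3Br, NaHMDS, THF, 0 °C → rt
Reagents that add atoms: methyltriphenylphosphonium bromide, C[P+](c1ccccc1)(c1ccccc1)c1ccccc1.[Br-]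
Why: Wittig methylenation of the aromatic aldehyde with the non-stabilised ylide, generated with a non-nucleophilic amide base so that the aryl silyl ethers survive.

**Step 6**
Reactants: 7 (2S,3S)-5-bromo-3-[3,5-bis(tert-butyldimethylsilyloxy)phenyl]-2-[4-(tert-butyldimethylsilyloxy)phenyl]-2,3-dihydrobenzofuran; 10 3,5-bis(tert-butyldimethylsilyloxy)styrene
Product: 11 (2S,3S)-trans-delta-viniferin penta(tert-butyldimethylsilyl) ether
Conditions: Pd2(dba)3 (2 mol %), P(t-Bu)3·HBF4 (8 mol %), Cy2NMe, 1,4-dioxane, 80 °C
Reagents that add atoms: none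
Why: Mizoroki–Heck coupling of the electron-rich aryl bromide with the styrene under bulky trialkylphosphine/hindered amine conditions should give the E-stilbene by syn-insertion and syn-β-hydride elimination, without touching the benzylic stereocentres or the aryl silyl ethers.

**Step 7**
Reactants: 11 (2S,3S)-trans-delta-viniferin penta(tert-butyldimethylsilyl) ether
Product: 12 (2S,3S)-trans-delta-viniferin
Conditions: TBAF, AcOH (1:1), THF, 0 °C → rt, Ar, dark
Reagents that add atoms: none
Why: Fluoride-mediated cleavage of the five aryl silyl ethers, buffered with acetic acid so that no free phenoxide opens the dihydrofuran ring at C2 or is oxidised by air, should release the pentaphenol with both stereocentres and the E-alkene intact.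

**Compound list**

1 | resveratrol, (E)-5-(4-hydroxystyryl)benzene-1,3-diol | Oc1ccc(/C=C/c2cc(O)cc(O)c2)cc1 | starting material
2 | (E)-3,5,4'-tris(tert-butyldimethylsilyloxy)stilbene | CC(C)(C)[Si](C)(C)Oc1ccc(/C=C/c2cc(O[Si](C)(C)C(C)(C)C)cc(O[Si](C)(C)C(C)(C)C)c2)cc1 | intermediate
3 | 2-amino-4-bromophenol | Nc1cc(Br)ccc1O | starting material
4 | 5-bromo-2-hydroxybenzenediazonium chloride | Oc1ccc(Br)cc1[N+]#N.[Cl-] | intermediate
5 | 4-bromo-6-diazocyclohexa-2,4-dien-1-one (4-bromo-o-benzoquinone 2-diazide) | [N-]=[N+]=C1C=C(Br)C=CC1=O | intermediate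
6 | 7-bromo-1-[3,5-bis(tert-butyldimethylsilyloxy)phenyl]-2-[4-(tert-butyldimethylsilyloxy)phenyl]spiro[2.5]octa-5,7-dien-4-one; aryl groups trans on the cyclopropane, C1 with the configuration of C3 in 7, drawn as the spiro epimer with C=O syn to the C1 aryl group (both spiro epimers converge on 7) | O=C1C=CC(Br)=C[C@]12[C@H](c3cc(O[Si](C)(C)C(C)(C)C)cc(O[Si](C)(C)C(C)(C)C)c3)[C@H]2c4ccc(O[Si](C)(C)C(C)(C)C)cc4 | intermediate
7 | (2S,3S)-5-bromo-3-[3,5-bis(tert-butyldimethylsilyloxy)phenyl]-2-[4-(tert-butyldimethylsilyloxy)phenyl]-2,3-dihydrobenzofuran (2,3-trans) | CC(C)(C)[Si](C)(C)Oc1ccc([C@H]2Oc3ccc(Br)cc3[C@@H]2c2cc(O[Si](C)(C)C(C)(C)C)cc(O[Si](C)(C)C(C)(C)C)c2)cc1 | intermediate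
8 | 3,5-dihydroxybenzaldehyde | O=Cc1cc(O)cc(O)c1 | starting material
9 | 3,5-bis(tert-butyldimethylsilyloxy)benzaldehyde | O=Cc1cc(O[Si](C)(C)C(C)(C)C)cc(O[Si](C)(C)C(C)(C)C)c1 | intermediate
10 | 3,5-bis(tert-butyldimethylsilyloxy)styrene | C=Cc1cc(O[Si](C)(C)C(C)(C)C)cc(O[Si](C)(C)C(C)(C)C)c1 | intermediate
11 | (2S,3S)-trans-delta-viniferin penta(tert-butyldimethylsilyl) ether | CC(C)(C)[Si](C)(C)Oc1ccc([C@H]2Oc3ccc(/C=C/c4cc(O[Si](C)(C)C(C)(C)C)cc(O[Si](C)(C)C(C)(C)C)c4)cc3[C@@H]2c2cc(O[Si](C)(C)C(C)(C)C)cc(O[Si](C)(C)C(C)(C)C)c2)cc1 | intermediate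
12 | (2S,3S)-trans-delta-viniferin | Oc1ccc([C@H]2Oc3ccc(/C=C/c4cc(O)cc(O)c4)cc3[C@@H]2c2cc(O)cc(O)c2)cc1 | target

**Step count**

Total steps: 7. Longest linear sequence: 4 steps (step 1 → 3 → 6 → 7; the branches through step 2 and through steps 4–5 are of equal or shorter length).

**Steps most likely to fail**

Step 3 (Proposed new method). Carbene transfer to the hindered trans-1,2-disubstituted alkene may be slower than carbene dimerisation, aromatic substitution on the resorcinol ring or decomposition of the quinone diazide, and enantioface discrimination may be poor. The fallback uses known chemistry, sets out from 2 and comes back to the route at 11, bypassing 5 and 7. Compound 2 and 1,4-benzoquinone are combined under Lewis-acid promotion (BF3·OEt2, CH2Cl2, −78 → −30 °C) in the known formal [3+2] cycloaddition of quinones with electron-rich styrenes and stilbenes: conjugate attack of the alkene on the activated quinone, closure of the quinone oxygen on the 4-silyloxybenzyl cation, then tautomerisation. This should give the racemic 2,3-trans adduct, an equimolar mixture of (2S,3S)-3-[3,5-bis(tert-butyldimethylsilyloxy)phenyl]-2-[4-(tert-butyldimethylsilyloxy)phenyl]-2,3-dihydrobenzofuran-5-ol F1 and its (2R,3R)-enantiomer F2. Preparative SFC on a chiral stationary phase separates F1. Triflation of F1 (PhNTf2, Et3N, DMAP, CH2Cl2) gives the (2S,3S)-5-trifluoromethanesulfonate F3. Heck coupling of F3 with 10 (Pd2(dba)3, P(t-Bu)3·HBF4, Cy2NMe, dioxane) gives 11, and step 7 follows unchanged.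

Step 7. Free phenoxide may drive ionisation of the C2–O bond (ring opening to a p-quinone methide, loss or epimerisation of the dihydrofuran), and the electron-rich pentaphenol may be oxidised by air or isomerised E/Z by light during a five-fold desilylation. The fallback sets out from 11 and comes back at 12. Each phenoxide is trapped as it is released by fluoride in the presence of acetic anhydride (CsF, Ac2O, DMF, rt), giving the robust (2S,3S)-trans-delta-viniferin pentaacetate F4, which can be purified without special precautions. The acetates are then removed under near-neutral transesterification (NH4OAc, MeOH/H2O, rt, Ar) to give 12.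

Step 6. Oxidative addition into the electron-rich aryl bromide may be sluggish, so that base-mediated desilylation at 80 °C and α-arylation of the styrene (1,1-diarylethene regioisomer) compete. The fallback sets out from 7 and comes back at 11. Stille coupling of 7 with tributyl(vinyl)stannane (Pd(PPh3)4, toluene, 100 °C) gives (2S,3S)-3-[3,5-bis(tert-butyldimethylsilyloxy)phenyl]-2-[4-(tert-butyldimethylsilyloxy)phenyl]-5-vinyl-2,3-dihydrobenzofuran F5. Ruthenium-catalysed olefin cross-metathesis of F5 with an excess of 10 (second-generation Hoveyda–Grubbs catalyst, CH2Cl2, 40 °C), neutral and E-selective for stilbenes, gives 11.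

**Further compounds**

F1 | step 3 | (2S,3S)-3-[3,5-bis(tert-butyldimethylsilyloxy)phenyl]-2-[4-(tert-butyldimethylsilyloxy)phenyl]-2,3-dihydrobenzofuran-5-ol | CC(C)(C)[Si](C)(C)Oc1ccc([C@H]2Oc3ccc(O)cc3[C@@H]2c2cc(O[Si](C)(C)C(C)(C)C)cc(O[Si](C)(C)C(C)(C)C)c2)cc1
F2 | step 3 | (2R,3R)-3-[3,5-bis(tert-butyldimethylsilyloxy)phenyl]-2-[4-(tert-butyldimethylsilyloxy)phenyl]-2,3-dihydrobenzofuran-5-ol (enantiomer of F1, removed by SFC) | CC(C)(C)[Si](C)(C)Oc1ccc([C@@H]2Oc3ccc(O)cc3[C@H]2c2cc(O[Si](C)(C)C(C)(C)C)cc(O[Si](C)(C)C(C)(C)C)c2)cc1
F3 | step 3 | (2S,3S)-3-[3,5-bis(tert-butyldimethylsilyloxy)phenyl]-2-[4-(tert-butyldimethylsilyloxy)phenyl]-2,3-dihydrobenzofuran-5-yl trifluoromethanesulfonate | CC(C)(C)[Si](C)(C)Oc1ccc([C@H]2Oc3ccc(OS(=O)(=O)C(F)(F)F)cc3[C@@H]2c2cc(O[Si](C)(C)C(C)(C)C)cc(O[Si](C)(C)C(C)(C)C)c2)cc1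
F4 | step 7 | (2S,3S)-trans-delta-viniferin pentaacetate | CC(=O)Oc1ccc([C@H]2Oc3ccc(/C=C/c4cc(OC(C)=O)cc(OC(C)=O)c4)cc3[C@@H]2c2cc(OC(C)=O)cc(OC(C)=O)c2)cc1
F5 | step 6 | (2S,3S)-3-[3,5-bis(tert-butyldimethylsilyloxy)phenyl]-2-[4-(tert-butyldimethylsilyloxy)phenyl]-5-vinyl-2,3-dihydrobenzofuran | CC(C)(C)[Si](C)(C)Oc1ccc([C@H]2Oc3ccc(C=C)cc3[C@@H]2c2cc(O[Si](C)(C)C(C)(C)C)cc(O[Si](C)(C)C(C)(C)C)c2)cc1
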